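The pyran ring of the isoflavan (O1, C2, C3, C4, fused at C4a and C8a) is opened into an A-ring o-quinone methide, O1=C8a–C4a=C4, and a (Z)-enol ether, C2=C3, whose C3 already carries the B ring as a bis-benzyl hydroquinone. One inverse-demand hetero-Diels–Alder reaction forms C4–C3 and O1–C2, closes the ring and sets C3 under control of a (1R,2S)-2-phenylcyclohexyl group on the enol ether oxygen. The methide is released below room temperature from an aryl tert-butyl carbonate aldehyde by hydride addition. Afterwards the auxiliary alkoxy group at C2 is replaced by hydrogen, three benzyl ethers are hydrogenolysed and air oxidises the hydroquinone to the quinone.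

Key step: step 10

Assumption: the (1R,2S) auxiliary is taken to shield the enol ether face that would lead to (3R), as a model of the s-trans enol ether with the phenyl group over the O–CH= face suggests; should the opposite sense be found, (1S,2R)-2-phenylcyclohexanol is used in step 9 and nothing else changes.

Step 1
Reactants: 1 syringaldehyde (4-hydroxy-3,5-dimethoxybenzaldehyde)
Product: 2 4-(benzyloxy)-3,5-dimethoxybenzaldehyde
Conditions: BnBr, K2CO3, DMF, 60 °C
Reagents that add atoms: benzyl bromide, BrCc1ccccc1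
Why: Williamson ether synthesis; the phenol, acidified by the para-formyl group, should be alkylated cleanly although it is flanked by two methoxy groups.

Step 2
Reactants: 2 4-(benzyloxy)-3,5-dimethoxybenzaldehyde
Product: 3 4-(benzyloxy)-2-bromo-3,5-dimethoxybenzaldehyde
Conditions: NBS, MeCN, 40 °C, dark
Reagents that add atoms: N-bromosuccinimide, O=C1CCC(=O)N1Br
Why: Electrophilic aromatic bromination; the only free positions (C2 and C6, equivalent) are ortho and para to methoxy groups, the first bromine retards a second, and the unactivated benzyl ring is not attacked under ionic conditions.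

Step 3
Reactants: 3 4-(benzyloxy)-2-bromo-3,5-dimethoxybenzaldehyde
Product: 4 4-(benzyloxy)-2-hydroxy-3,5-dimethoxybenzaldehyde
Conditions: Cu(acac)2 (5 mol %), N,N'-bis(4-hydroxy-2,6-dimethylphenyl)oxalamide (5 mol %), LiOH·H2O, DMSO/H2O, 80 °C; then 1 M HCl
Reagents that add atoms: lithium hydroxide, [Li+].[OH-]
Why: Ullmann-type copper-catalysed hydroxylation of an aryl bromide, assisted by the ortho-formyl group; the phenoxide that forms deactivates the aldehyde towards hydroxide and the benzyl ether is inert.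

Step 4
Reactants: 4 4-(benzyloxy)-2-hydroxy-3,5-dimethoxybenzaldehyde
Product: 5 4-(benzyloxy)-2-[(tert-butoxycarbonyl)oxy]-3,5-dimethoxybenzaldehyde
Conditions: Boc2O, i-Pr2NEt, DMAP (cat.), CH2Cl2, 0 °C → rt
Reagents that add atoms: di-tert-butyl dicarbonate, CC(C)(C)OC(=O)OC(=O)OC(C)(C)C
Why: DMAP-catalysed O-acylation of the phenol gives the aryl tert-butyl carbonate under conditions that leave the aldehyde untouched.

Step 5
Reactants: 6 2,3-dimethoxyphenol
Product: 7 2,3-dimethoxy-1,4-benzoquinone
Conditions: (KSO3)2NO (2.2 equiv), KH2PO4, H2O/acetone, rt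
Reagents that add atoms: Fremy's salt (dipotassium nitrosodisulfonate), [K+].[K+].[O]N(S(=O)(=O)[O-])S(=O)(=O)[O-]
Why: Teuber oxidation; a phenol with a free para position should be oxidised by the nitroxyl radical to the p-benzoquinone.

Step 6
Reactants: 7 2,3-dimethoxy-1,4-benzoquinone
Product: 9 1,4-bis(benzyloxy)-2,3-dimethoxybenzene, via 2,3-dimethoxybenzene-1,4-diol 8 (not isolated)
Conditions: Na2S2O4, THF/H2O, rt, N2; then KOH, BnBr, Bu4NBr (cat.), rt
Reagents that add atoms: benzyl bromide, BrCc1ccccc1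
Why: Dithionite reduction of the quinone followed in the same flask by a double phase-transfer Williamson benzylation, so that the air-sensitive hydroquinone is never handled.

Step 7
Reactants: 9 1,4-bis(benzyloxy)-2,3-dimethoxybenzene
Product: 10 2,5-bis(benzyloxy)-3,4-dimethoxybenzaldehyde
Conditions: POCl3, DMF, 0 → 70 °C; then ice/H2O
Reagents that add atoms: N,N-dimethylformamide, CN(C)C=O; water, O
Why: Vilsmeier–Haack formylation; the two free positions are equivalent and each is ortho to a benzyloxy and para to a methoxy group, so one aldehyde should form without a Lewis acid that could cleave benzyl ethers.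

Step 8
Reactants: 10 2,5-bis(benzyloxy)-3,4-dimethoxybenzaldehyde
Product: 11 1,4-bis(benzyloxy)-5-ethynyl-2,3-dimethoxybenzene
Conditions: dimethyl (1-diazo-2-oxopropyl)phosphonate, K2CO3, MeOH/THF, rt
Reagents that add atoms: Ohira–Bestmann reagent, CC(=O)C(=[N+]=[N-])P(=O)(OC)OC
Why: Seyferth–Gilbert homologation in the Ohira–Bestmann variant converts the aryl aldehyde into the terminal alkyne under mild carbonate conditions that the benzyl ethers tolerate.

Step 9
Reactants: 11 1,4-bis(benzyloxy)-5-ethynyl-2,3-dimethoxybenzene, 12 (1R,2S)-trans-2-phenylcyclohexanol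
Product: 13 1,4-bis(benzyloxy)-2,3-dimethoxy-5-[(Z)-2-{[(1R,2S)-2-phenylcyclohexyl]oxy}ethenyl]benzene
Conditions: KOt-Bu (20 mol %), DMSO, 50 °C, N2; stopped at full conversion
Reagents that add atoms: none
Why: Base-catalysed anti-Markovnikov hydroalkoxylation of an arylacetylene; the alkoxide of 12 adds to the terminal carbon and anti protonation of the benzylic vinyl anion gives the Z-enol ether kinetically, while the C–O bond and both stereocentres of the auxiliary are untouched.

Step 10
Reactants: 5 4-(benzyloxy)-2-[(tert-butoxycarbonyl)oxy]-3,5-dimethoxybenzaldehyde, 13 1,4-bis(benzyloxy)-2,3-dimethoxy-5-[(Z)-2-{[(1R,2S)-2-phenylcyclohexyl]oxy}ethenyl]benzene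
Product: 17 (2S,3S)-7-(benzyloxy)-3-[2,5-bis(benzyloxy)-3,4-dimethoxyphenyl]-6,8-dimethoxy-2-{[(1R,2S)-2-phenylcyclohexyl]oxy}chroman (2,3-cis), via lithium benzylic alkoxide 14 (not isolated), via carbonate-shifted lithium phenoxide 15 (not isolated), via o-quinone methide 16 (not isolated)
Conditions: 13 (1.5 equiv), L-Selectride (1.0 equiv), PhMe/THF, −78 °C; then MgBr2·OEt2 (1.2 equiv), −78 °C → rt
Reagents that add atoms: none
Why: One equivalent of the hindered borohydride reduces the aldehyde of 5 at −78 °C to alkoxide 14 and is spent before any methide exists; the carbonate then moves from the phenolic to the benzylic oxygen through a six-membered transition state (15), and after addition of the magnesium salt and warming the phenoxide expels tert-butyl carbonate to give o-quinone methide 16. The closest known reaction type is the low-temperature o-quinone methide hetero-Diels–Alder reaction with chiral enol ethers (inverse electron demand, concerted but asynchronous): the nucleophilic aryl-bearing carbon of 13 bonds to the methide carbon (C4–C3) and the carbonyl oxygen to the alkoxy-bearing carbon (O1–C2), so the six-membered pyran ring closes by [4+2] cycloaddition with rearomatisation of the A ring. The oxygen donor on C2 fixes the 3-aryl regiochemistry. C3 is controlled by the auxiliary, whose phenyl group covers one face of the s-trans enol ether, and because the methide carbon is a CH2 group only the enol ether face decides the outcome; C2 follows from the Z geometry and suprafacial addition (2,3-cis) and is removed in step 11. The step needs high facial selectivity and a geometrically pure Z-enol ether, secured by the phenyl shield and by step 9, and any minor diastereomer should be separable because the auxiliary is still attached.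

Step 11
Reactants: 17 (2S,3S)-7-(benzyloxy)-3-[2,5-bis(benzyloxy)-3,4-dimethoxyphenyl]-6,8-dimethoxy-2-{[(1R,2S)-2-phenylcyclohexyl]oxy}chroman
Product: 18 (3S)-7-(benzyloxy)-3-[2,5-bis(benzyloxy)-3,4-dimethoxyphenyl]-6,8-dimethoxychroman
Conditions: Et3SiH (5 equiv), BF3·OEt2, CH2Cl2, −78 → −30 °C; aq. NaHCO3
Reagents that add atoms: none
Why: Ionic reduction of an acetal with silane and Lewis acid; BF3 ionises the exocyclic C2–O bond and the oxocarbenium ion should be reduced at once by excess silane at low temperature, so C2 becomes CH2, C3 is not a reacting centre and keeps its configuration, and the auxiliary alcohol is recovered.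

Step 12
Reactants: 18 (3S)-7-(benzyloxy)-3-[2,5-bis(benzyloxy)-3,4-dimethoxyphenyl]-6,8-dimethoxychroman
Product: 20 5-[(3S)-7-hydroxy-6,8-dimethoxychroman-3-yl]-2,3-dimethoxycyclohexa-2,5-diene-1,4-dione (CNP0121136.1), via hydroquinone triol 19 (not isolated)
Conditions: H2 (1 atm), 10% Pd/C, EtOAc/MeOH, rt; filter; then air (O2), rt
Reagents that add atoms: none
Why: Hydrogenolysis of the three aryl benzyl ethers gives the triol, whose electron-rich 2,3-dimethoxyhydroquinone ring should autoxidise to the p-quinone once the catalyst is removed, while the A-ring phenol is not oxidised by oxygen and C3, which has no cleavable benzylic C–O bond, is untouched.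

Compound list
1 | syringaldehyde (4-hydroxy-3,5-dimethoxybenzaldehyde) | COc1cc(C=O)cc(OC)c1O | starting material
2 | 4-(benzyloxy)-3,5-dimethoxybenzaldehyde | O=Cc1cc(OC)c(OCc2ccccc2)c(OC)c1 | intermediate
3 | 4-(benzyloxy)-2-bromo-3,5-dimethoxybenzaldehyde | O=Cc1cc(OC)c(OCc2ccccc2)c(OC)c1Br | intermediate
4 | 4-(benzyloxy)-2-hydroxy-3,5-dimethoxybenzaldehyde | O=Cc1cc(OC)c(OCc2ccccc2)c(OC)c1O | intermediate
5 | 4-(benzyloxy)-2-[(tert-butoxycarbonyl)oxy]-3,5-dimethoxybenzaldehyde | O=Cc1cc(OC)c(OCc2ccccc2)c(OC)c1OC(=O)OC(C)(C)C | intermediate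
6 | 2,3-dimethoxyphenol | COc1cccc(O)c1OC | starting material
7 | 2,3-dimethoxy-1,4-benzoquinone | COC1=C(OC)C(=O)C=CC1=O | intermediate
8 | 2,3-dimethoxybenzene-1,4-diol (formed in the flask) | COc1c(O)ccc(O)c1OC | intermediate
9 | 1,4-bis(benzyloxy)-2,3-dimethoxybenzene | COc1c(OCc2ccccc2)ccc(OCc2ccccc2)c1OC | intermediate
10 | 2,5-bis(benzyloxy)-3,4-dimethoxybenzaldehyde | O=Cc1cc(OCc2ccccc2)c(OC)c(OC)c1OCc1ccccc1 | intermediate
11 | 1,4-bis(benzyloxy)-5-ethynyl-2,3-dimethoxybenzene | C#Cc1cc(OCc2ccccc2)c(OC)c(OC)c1OCc1ccccc1 | intermediate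
12 | (1R,2S)-trans-2-phenylcyclohexanol | O[C@@H]1CCCC[C@H]1c1ccccc1 | starting material
13 | 1,4-bis(benzyloxy)-2,3-dimethoxy-5-[(Z)-2-{[(1R,2S)-2-phenylcyclohexyl]oxy}ethenyl]benzene | c1ccccc1[C@@H]1CCCC[C@H]1O/C=C\c1cc(OCc2ccccc2)c(OC)c(OC)c1OCc1ccccc1 | intermediate
14 | lithium {4-(benzyloxy)-2-[(tert-butoxycarbonyl)oxy]-3,5-dimethoxyphenyl}methanolate (formed in the flask) | [Li+].[O-]Cc1cc(OC)c(OCc2ccccc2)c(OC)c1OC(=O)OC(C)(C)C | intermediate
15 | lithium 3-(benzyloxy)-6-{[(tert-butoxycarbonyl)oxy]methyl}-2,4-dimethoxyphenolate (formed in the flask) | [Li+].[O-]c1c(COC(=O)OC(C)(C)C)cc(OC)c(OCc2ccccc2)c1OC | intermediate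
16 | 3-(benzyloxy)-2,4-dimethoxy-6-methylidenecyclohexa-2,4-dien-1-one, the o-quinone methide (formed in the flask) | C=C1C=C(OC)C(OCc2ccccc2)=C(OC)C1=O | intermediate
17 | (2S,3S)-7-(benzyloxy)-3-[2,5-bis(benzyloxy)-3,4-dimethoxyphenyl]-6,8-dimethoxy-2-{[(1R,2S)-2-phenylcyclohexyl]oxy}chroman (2,3-cis) | c1ccccc1[C@@H]1CCCC[C@H]1O[C@H]1Oc2c(OC)c(OCc3ccccc3)c(OC)cc2C[C@H]1c1cc(OCc2ccccc2)c(OC)c(OC)c1OCc1ccccc1 | intermediate
18 | (3S)-7-(benzyloxy)-3-[2,5-bis(benzyloxy)-3,4-dimethoxyphenyl]-6,8-dimethoxychroman | COc1c(OC)c(OCc2ccccc2)c([C@H]2COc3c(cc(OC)c(OCc4ccccc4)c3OC)C2)cc1OCc1ccccc1 | intermediate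
19 | (3S)-3-(2,5-dihydroxy-3,4-dimethoxyphenyl)-6,8-dimethoxychroman-7-ol (formed in the flask) | COc1c(OC)c(O)c([C@H]2COc3c(cc(OC)c(O)c3OC)C2)cc1O | intermediate
20 | 5-[(3S)-7-hydroxy-6,8-dimethoxychroman-3-yl]-2,3-dimethoxycyclohexa-2,5-diene-1,4-dione (CNP0121136.1) | COC1=C(OC)C(=O)C([C@H]2COc3c(cc(OC)c(O)c3OC)C2)=CC1=O | target

Total step count: 12 (steps 1–4 for the A-ring aldehyde, steps 5–9 for the enol ether, steps 10–12 for the union and endgame).
Longest linear sequence: 8 steps (steps 5–12, from 2,3-dimethoxyphenol).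

Steps most likely to fail

Step 10. The cycloaddition may show poor facial discrimination on the enol ether, or the methide may be consumed by residual hydride or by self-condensation before the bulky enol ether engages. The fallback builds C3 by auxiliary-controlled enolate alkylation and closes the pyran ring by etherification. It sets out from aldehydes 10 and 4 and comes back to the route at 18. Aldehyde 10 would be homologated with TosMIC (t-BuOK, DME, −40 °C; then MeOH, reflux) to [2,5-bis(benzyloxy)-3,4-dimethoxyphenyl]acetonitrile F1 and hydrolysed (KOH, aqueous ethanol, reflux) to [2,5-bis(benzyloxy)-3,4-dimethoxyphenyl]acetic acid F2. Its pivaloyl mixed anhydride would acylate lithiated (S)-4-benzyl-2-oxazolidinone to give the (4S)-N-arylacetyl oxazolidinone F3. Salicylaldehyde 4 would be O-allylated (allyl bromide, K2CO3, DMF) to 2-(allyloxy)-4-(benzyloxy)-3,5-dimethoxybenzaldehyde F4, reduced (NaBH4, MeOH) to the benzyl alcohol F5 and converted (PBr3, Et2O, 0 °C) into the benzyl bromide F6. The sodium enolate of F3 (NaHMDS, THF, −78 °C) should be alkylated by F6 on the face away from the benzyl group of the oxazolidinone, giving the (2S)-alkylated imide F7. LiBH4 would then release the oxazolidinone and give the primary alcohol F8, Pd(PPh3)4 and morpholine would remove the allyl group to give the phenol alcohol F9, and a Mitsunobu reaction (PPh3, DIAD, THF) would close O1–C2 to give 18.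

Step 9. The hindered alkoxide may add slowly to the electron-rich arylalkyne, and the kinetic Z-enol ether may drift towards E under the basic conditions, which would lower the enantiomeric purity at C3 after step 10. The fallback obtains the Z geometry by syn semi-hydrogenation of an ynol ether. It sets out from 9 and 12 and comes back at 13. Arene 9 would be iodinated (NIS, TFA cat., MeCN) to 1,4-bis(benzyloxy)-5-iodo-2,3-dimethoxybenzene F10. The potassium alkoxide of 12 (KH, THF) would add to trichloroethylene to give the (E)-1,2-dichlorovinyl ether F11, which n-BuLi (THF, −78 °C) followed by methanol should convert into the terminal ynol ether F12. Sonogashira coupling of F12 with F10 (Pd(PPh3)2Cl2, CuI, i-Pr2NH) would give the aryl ynol ether F13. Hydrogenation over Lindlar catalyst with quinoline would then give 13; the poisoned catalyst should leave the aryl benzyl ethers intact.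

Step 11. The oxocarbenium ion may lose the C3 proton, which would erode the stereocentre through a 4H-chromene, or the ring O1–C2 bond may ionise in place of the exocyclic one and lead to a ring-opened ether. The fallback replaces the anhydrous Lewis acid reduction by hydrolysis, carbonyl reduction and ring closure. It sets out from 17 and comes back at 18. Acetal 17 would be hydrolysed (1 M HCl, THF/H2O, rt), where water should trap the cation quickly, to give the lactol F14 with recovery of 12. The lactol would be reduced through its open hydroxy aldehyde form (NaBH4, EtOH, 0 °C) to the phenol alcohol F9, the same compound that the fallback for step 10 passes through. Mitsunobu etherification (PPh3, DIAD, THF) would then give 18.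

Further compounds
F1 | step 10 | [2,5-bis(benzyloxy)-3,4-dimethoxyphenyl]acetonitrile | N#CCc1cc(OCc2ccccc2)c(OC)c(OC)c1OCc1ccccc1
F2 | step 10 | [2,5-bis(benzyloxy)-3,4-dimethoxyphenyl]acetic acid | OC(=O)Cc1cc(OCc2ccccc2)c(OC)c(OC)c1OCc1ccccc1
F3 | step 10 | (4S)-4-benzyl-3-{[2,5-bis(benzyloxy)-3,4-dimethoxyphenyl]acetyl}-1,3-oxazolidin-2-one | O=C(Cc1cc(OCc2ccccc2)c(OC)c(OC)c1OCc1ccccc1)N1[C@@H](Cc2ccccc2)COC1=O
F4 | step 10 | 2-(allyloxy)-4-(benzyloxy)-3,5-dimethoxybenzaldehyde | O=Cc1cc(OC)c(OCc2ccccc2)c(OC)c1OCC=C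
F5 | step 10 | [2-(allyloxy)-4-(benzyloxy)-3,5-dimethoxyphenyl]methanol | OCc1cc(OC)c(OCc2ccccc2)c(OC)c1OCC=C
F6 | step 10 | 1-(allyloxy)-3-(benzyloxy)-6-(bromomethyl)-2,4-dimethoxybenzene | BrCc1cc(OC)c(OCc2ccccc2)c(OC)c1OCC=C
F7 | step 10 | (4S)-3-{(2S)-3-[2-(allyloxy)-4-(benzyloxy)-3,5-dimethoxyphenyl]-2-[2,5-bis(benzyloxy)-3,4-dimethoxyphenyl]propanoyl}-4-benzyl-1,3-oxazolidin-2-one | O=C([C@@H](Cc1cc(OC)c(OCc2ccccc2)c(OC)c1OCC=C)c1cc(OCc2ccccc2)c(OC)c(OC)c1OCc1ccccc1)N1[C@@H](Cc2ccccc2)COC1=O
F8 | step 10 | (2S)-3-[2-(allyloxy)-4-(benzyloxy)-3,5-dimethoxyphenyl]-2-[2,5-bis(benzyloxy)-3,4-dimethoxyphenyl]propan-1-ol | OC[C@@H](Cc1cc(OC)c(OCc2ccccc2)c(OC)c1OCC=C)c1cc(OCc2ccccc2)c(OC)c(OC)c1OCc1ccccc1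
F9 | step 10 | (2S)-3-[4-(benzyloxy)-2-hydroxy-3,5-dimethoxyphenyl]-2-[2,5-bis(benzyloxy)-3,4-dimethoxyphenyl]propan-1-ol | OC[C@@H](Cc1cc(OC)c(OCc2ccccc2)c(OC)c1O)c1cc(OCc2ccccc2)c(OC)c(OC)c1OCc1ccccc1
F10 | step 9 | 1,4-bis(benzyloxy)-5-iodo-2,3-dimethoxybenzene | COc1c(OCc2ccccc2)cc(I)c(OCc2ccccc2)c1OC
F11 | step 9 | (1R,2S)-1-{[(E)-1,2-dichloroethenyl]oxy}-2-phenylcyclohexane | Cl/C=C(/Cl)O[C@@H]1CCCC[C@H]1c1ccccc1
F12 | step 9 | (1R,2S)-1-(ethynyloxy)-2-phenylcyclohexane | C#CO[C@@H]1CCCC[C@H]1c1ccccc1
F13 | step 9 | 1,4-bis(benzyloxy)-2,3-dimethoxy-5-({[(1R,2S)-2-phenylcyclohexyl]oxy}ethynyl)benzene | c1ccccc1[C@@H]1CCCC[C@H]1OC#Cc1cc(OCc2ccccc2)c(OC)c(OC)c1OCc1ccccc1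
F14 | step 11 | (3S)-7-(benzyloxy)-3-[2,5-bis(benzyloxy)-3,4-dimethoxyphenyl]-6,8-dimethoxychroman-2-ol (mixture of anomers) | OC1Oc2c(OC)c(OCc3ccccc3)c(OC)cc2C[C@H]1c1cc(OCc2ccccc2)c(OC)c(OC)c1OCc1ccccc1
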